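**Retrosynthetic overview**

1. The target comes from its hexabenzyl ether by one neutral hydrogenolysis at the very end.
2. Key disconnection: the C2–C1' bond of the 3-hydroxychromanone unit. The finished (2S)-flavanone–biaryl half, as the arylzinc made from its aryl iodide, is added to 5,7-bis(benzyloxy)chromone by Rh-catalysed asymmetric conjugate arylation; the C3 enolate is trapped as an enol silane and oxidised in the same flask (Rubottom), so one operation gives the C–C bond, C2, the C3–O bond and C3 (trans).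
3. Enabling feature: C2 and C3 of ring C of that unit are the β- and α-carbons of the vinylogous ester O1–C2=C3–C4=O of a chromone, and C1' is an aryl carbon (para to the ring-B oxygen) that can carry a metal. The 3-deoxy skeleton is C2-symmetric (two homotopic chromanone rings), so the hydroxyl has to enter while the new ring alone is an enol silane.
4. The flavanone half comes from an iodo-boronic acid of 2,2'-bis(benzyloxy)biphenyl and the same chromone (Rh-catalysed asymmetric 1,4-addition); the biaryl comes from 2,2'-biphenol by benzylation, double para-iodination and mono I/Mg exchange–borylation.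
5. Ring order: all benzene rings are bought. The only ring built is the pyranone ring of the chromone (enaminone cyclisation from 2',4',6'-trihydroxyacetophenone); it is made once and becomes ring C of the flavanone unit first (step 6) and ring C of the flavanonol unit second (step 7).

Key step: step 7

Assumption: the sense of induction of the Rh(I)/(S)-bisphosphine catalysts on the chromone is taken by analogy with 2-cyclohexenone and N-acyl-4-quinolones; if a model addition shows the opposite sense, the (R)-ligands are used in steps 6 and 7.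

**Route**

Step 1
Reactants: 1 2',4',6'-trihydroxyacetophenone
Product: 2 1-[2,4-bis(benzyloxy)-6-hydroxyphenyl]ethan-1-one
Conditions: BnBr (2.1 equiv), K2CO3, DMF, rt
Reagents that add atoms: benzyl bromide BrCc1ccccc1
Why: Williamson ether synthesis; the ortho hydroxyl that is hydrogen-bonded to the acetyl carbonyl is the least nucleophilic, so alkylation should stop at the 2,4-dibenzyl ether.

Step 2
Reactants: 2 1-[2,4-bis(benzyloxy)-6-hydroxyphenyl]ethan-1-one
Product: 4 5,7-bis(benzyloxy)-4H-chromen-4-one, via enaminone 3 (not isolated)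
Conditions: DMF-DMA, toluene, 100 °C; then conc. HCl, CH2Cl2, rt
Reagents that add atoms: N,N-dimethylformamide dimethyl acetal COC(OC)N(C)C
Why: Enaminone formation from the methyl ketone, then acid-promoted addition of the phenol to the enaminone β-carbon with loss of dimethylamine (standard chromone synthesis), which closes the pyranone ring at O1–C2.

Step 3
Reactants: 5 2,2'-biphenol
Product: 6 2,2'-bis(benzyloxy)-1,1'-biphenyl
Conditions: BnBr (2.3 equiv), K2CO3, DMF, 60 °C
Reagents that add atoms: benzyl bromide BrCc1ccccc1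
Why: Williamson ether synthesis on both phenols.

Step 4
Reactants: 6 2,2'-bis(benzyloxy)-1,1'-biphenyl
Product: 7 2,2'-bis(benzyloxy)-5,5'-diiodo-1,1'-biphenyl
Conditions: NIS (2.1 equiv), TFA (cat.), MeCN, rt
Reagents that add atoms: N-iodosuccinimide O=C1CCC(=O)N1I
Why: Electrophilic aromatic iodination; each alkoxy group directs para, the ortho position is flanked by the benzyloxy group, and the unactivated benzyl phenyl rings should not react.

Step 5
Reactants: 7 2,2'-bis(benzyloxy)-5,5'-diiodo-1,1'-biphenyl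
Product: 10 [6,2'-bis(benzyloxy)-5'-iodo-[1,1'-biphenyl]-3-yl]boronic acid, via arylmagnesium chloride 8 (not isolated), via diisopropyl boronate 9 (not isolated)
Conditions: iPrMgCl·LiCl (1.0 equiv), THF, 0 °C; B(OiPr)3, 0 °C to rt; 1 M HCl
Reagents that add atoms: triisopropyl borate CC(C)OB(OC(C)C)OC(C)C (boron); water O (the two OH oxygens); in intermediate 8 only: isopropylmagnesium chloride CC(C)[Mg]Cl
Why: Iodine–magnesium exchange with the turbo-Grignard reagent, borate trapping and hydrolysis; the C2-symmetric diiodide can give only one mono-Grignard species, the first exchange should slow the second by making the other ring more electron-rich, and unchanged 7 is recycled.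

Step 6
Reactants: 10 [6,2'-bis(benzyloxy)-5'-iodo-[1,1'-biphenyl]-3-yl]boronic acid, 4 5,7-bis(benzyloxy)-4H-chromen-4-one
Product: 11 (2S)-5,7-bis(benzyloxy)-2-[6,2'-bis(benzyloxy)-5'-iodo-[1,1'-biphenyl]-3-yl]chroman-4-one
Conditions: 4 (1.5 equiv), [Rh(OH)(cod)]2 (2.5 mol %), (S)-MeO-F12-BIPHEP (5.5 mol %), toluene/H2O 10:1, 40 °C
Reagents that add atoms: none
Why: Rh(I)-catalysed asymmetric 1,4-addition of an arylboronic acid to a chromone (Hayashi–Miyaura reaction); the aryl–Rh species adds to C2 on the face chosen by the ligand and sets the 2S centre, and the base-free conditions should keep the flavanone from ring-opening and leave the aryl iodide intact.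

Step 7
Reactants: 11 (2S)-5,7-bis(benzyloxy)-2-[6,2'-bis(benzyloxy)-5'-iodo-[1,1'-biphenyl]-3-yl]chroman-4-one, 4 5,7-bis(benzyloxy)-4H-chromen-4-one
Product: 16 (2R,3R)-5,7-bis(benzyloxy)-2-{6,2'-bis(benzyloxy)-5'-[(2S)-5,7-bis(benzyloxy)-4-oxochroman-2-yl]-[1,1'-biphenyl]-3-yl}-3-hydroxychroman-4-one, via diarylzinc 12 (not isolated), via enol silane 13 (not isolated), via silyloxy epoxide 14 (not isolated), via 3-silyloxy ketone 15 (not isolated)
Conditions: iPr2Zn (0.55 equiv), Li(acac) (10 mol %), Et2O/NMP, 25 °C, then vacuum; 4 (1.5 equiv), [RhCl((S)-binap)]2 (3 mol %), TMSCl (2 equiv), THF, 20 °C; DMDO, acetone, −40 to 0 °C; citric acid, MeOH, rt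
Reagents that add atoms: dimethyldioxirane CC1(C)OO1 (the C3 oxygen); in intermediates 12–15 only: diisopropylzinc CC(C)[Zn]C(C)C, chlorotrimethylsilane C[Si](C)(C)Cl
Why: Proposed new method: the ketone-tolerant Li(acac)-catalysed iodine–zinc exchange turns 11 into diarylzinc 12, whose aryl group passes from Zn to Rh and adds across C2=C3 of chromone 4 on the face selected by (S)-BINAP, and the oxa-π-allyl rhodium is silylated by TMSCl to enol silane 13 with return of Rh–Cl; the closest known reaction type is the Rh/BINAP-catalysed 1,4-addition of arylzinc chlorides to N-acyl-4-quinolones with TMSCl, which has not been shown on chromones, with a ketone-bearing arylzinc, or telescoped with an oxidation. Dimethyldioxirane then epoxidises the enol ether (Rubottom oxidation, known for flavanone enol silanes) and silyloxy epoxide 14 opens with 1,4-silyl shift to 15, which mild acid desilylates. No ring of the product is closed in this step; the oxirane of 14 is a transient formed by oxygen-atom transfer. C2 (R in 16, spatially the same arrangement as the 2S centre of the flavanone unit) is set by the catalyst, the stereocentre of 11 being remote, and C3 (R) is set by C2, because the oxidant should attack the face of C3=C4 opposite the pseudo-axial 2-aryl group, which gives the 2,3-trans ketol. The step needs site selectivity between two chromanone units that are homotopic in the 3-deoxy compound: only the unit born here exists as an enol silane, while the ketone of 11 meets neither a base nor a nucleophile strong enough to add to it. Regiochemistry is fixed by the C–I bond (ipso) on one side and by the β-carbon of the vinylogous ester on the other, and removal of 2-iodopropane before the oxidation keeps electrophilic iodine away from the electron-rich rings.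

Step 8
Reactants: 16 (2R,3R)-5,7-bis(benzyloxy)-2-{6,2'-bis(benzyloxy)-5'-[(2S)-5,7-bis(benzyloxy)-4-oxochroman-2-yl]-[1,1'-biphenyl]-3-yl}-3-hydroxychroman-4-one
Product: 17 (2R,3R)-2-{5'-[(2S)-5,7-dihydroxy-4-oxochroman-2-yl]-6,2'-dihydroxy-[1,1'-biphenyl]-3-yl}-3,5,7-trihydroxychroman-4-one (CNP0201582.1)
Conditions: H2 (1 atm), Pd(OH)2/C, THF/MeOH, rt
Reagents that add atoms: none
Why: Catalytic hydrogenolysis of the six aryl benzyl ethers under neutral conditions, which should leave the ketones, the ketol and the three base-sensitive stereocentres untouched.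

**Compound list**

1 | 2',4',6'-trihydroxyacetophenone | CC(=O)c1c(O)cc(O)cc1O | starting material
2 | 1-[2,4-bis(benzyloxy)-6-hydroxyphenyl]ethan-1-one | CC(=O)c1c(O)cc(OCc2ccccc2)cc1OCc1ccccc1 | intermediate
3 | (E)-1-[2,4-bis(benzyloxy)-6-hydroxyphenyl]-3-(dimethylamino)prop-2-en-1-one (enaminone) | CN(C)/C=C/C(=O)c1c(O)cc(OCc2ccccc2)cc1OCc1ccccc1 | intermediate
4 | 5,7-bis(benzyloxy)-4H-chromen-4-one | O=c1ccoc2cc(OCc3ccccc3)cc(OCc3ccccc3)c12 | intermediate
5 | 2,2'-biphenol | Oc1ccccc1-c1ccccc1O | starting material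
6 | 2,2'-bis(benzyloxy)-1,1'-biphenyl | c1ccc(COc2ccccc2-c2ccccc2OCc2ccccc2)cc1 | intermediate
7 | 2,2'-bis(benzyloxy)-5,5'-diiodo-1,1'-biphenyl | Ic1ccc(OCc2ccccc2)c(c1)-c1cc(I)ccc1OCc1ccccc1 | intermediate
8 | [6,2'-bis(benzyloxy)-5'-iodo-[1,1'-biphenyl]-3-yl]magnesium chloride | Cl[Mg]c1ccc(OCc2ccccc2)c(c1)-c1cc(I)ccc1OCc1ccccc1 | intermediate
9 | diisopropyl [6,2'-bis(benzyloxy)-5'-iodo-[1,1'-biphenyl]-3-yl]boronate | CC(C)OB(OC(C)C)c1ccc(OCc2ccccc2)c(c1)-c1cc(I)ccc1OCc1ccccc1 | intermediate
10 | [6,2'-bis(benzyloxy)-5'-iodo-[1,1'-biphenyl]-3-yl]boronic acid | OB(O)c1ccc(OCc2ccccc2)c(c1)-c1cc(I)ccc1OCc1ccccc1 | intermediate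
11 | (2S)-5,7-bis(benzyloxy)-2-[6,2'-bis(benzyloxy)-5'-iodo-[1,1'-biphenyl]-3-yl]chroman-4-one | O=C1C[C@@H](c2ccc(OCc6ccccc6)c(-c3cc(I)ccc3OCc6ccccc6)c2)Oc2cc(OCc6ccccc6)cc(OCc6ccccc6)c21 | intermediate
12 | bis{6,2'-bis(benzyloxy)-5'-[(2S)-5,7-bis(benzyloxy)-4-oxochroman-2-yl]-[1,1'-biphenyl]-3-yl}zinc | O=C1C[C@@H](c2ccc(OCc6ccccc6)c(-c3cc([Zn]c7ccc(OCc6ccccc6)c(c7)-c7cc(ccc7OCc6ccccc6)[C@@H]7CC(=O)c8c(OCc6ccccc6)cc(OCc6ccccc6)cc8O7)ccc3OCc6ccccc6)c2)Oc2cc(OCc6ccccc6)cc(OCc6ccccc6)c21 | intermediate
13 | (2S)-5,7-bis(benzyloxy)-2-{6,2'-bis(benzyloxy)-5'-[(2S)-5,7-bis(benzyloxy)-4-(trimethylsilyloxy)-2H-chromen-2-yl]-[1,1'-biphenyl]-3-yl}chroman-4-one (enol silane of the new unit) | O=C1C[C@@H](c2ccc(OCc6ccccc6)c(-c3cc([C@H]4Oc5cc(OCc6ccccc6)cc(OCc6ccccc6)c5C(O[Si](C)(C)C)=C4)ccc3OCc6ccccc6)c2)Oc2cc(OCc6ccccc6)cc(OCc6ccccc6)c21 | intermediate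
14 | 3,4-epoxide of 13 at the enol ether double bond, epoxide oxygen trans to the 2-aryl group, C4 carrying OSiMe3 (silyloxy epoxide) | O=C1C[C@@H](c2ccc(OCc6ccccc6)c(-c3cc([C@H]4Oc5cc(OCc6ccccc6)cc(OCc6ccccc6)c5[C@]7(O[Si](C)(C)C)O[C@H]47)ccc3OCc6ccccc6)c2)Oc2cc(OCc6ccccc6)cc(OCc6ccccc6)c21 | intermediate
15 | (2S)-5,7-bis(benzyloxy)-2-{6,2'-bis(benzyloxy)-5'-[(2R,3R)-5,7-bis(benzyloxy)-4-oxo-3-(trimethylsilyloxy)chroman-2-yl]-[1,1'-biphenyl]-3-yl}chroman-4-one | O=C1C[C@@H](c2ccc(OCc6ccccc6)c(-c3cc([C@H]4Oc5cc(OCc6ccccc6)cc(OCc6ccccc6)c5C(=O)[C@@H]4O[Si](C)(C)C)ccc3OCc6ccccc6)c2)Oc2cc(OCc6ccccc6)cc(OCc6ccccc6)c21 | intermediate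
16 | (2R,3R)-5,7-bis(benzyloxy)-2-{6,2'-bis(benzyloxy)-5'-[(2S)-5,7-bis(benzyloxy)-4-oxochroman-2-yl]-[1,1'-biphenyl]-3-yl}-3-hydroxychroman-4-one | O=C1C[C@@H](c2ccc(OCc6ccccc6)c(-c3cc([C@H]4Oc5cc(OCc6ccccc6)cc(OCc6ccccc6)c5C(=O)[C@@H]4O)ccc3OCc6ccccc6)c2)Oc2cc(OCc6ccccc6)cc(OCc6ccccc6)c21 | intermediate
17 | (2R,3R)-2-{5'-[(2S)-5,7-dihydroxy-4-oxochroman-2-yl]-6,2'-dihydroxy-[1,1'-biphenyl]-3-yl}-3,5,7-trihydroxychroman-4-one | O=C1C[C@@H](c2ccc(O)c(-c3cc([C@H]4Oc5cc(O)cc(O)c5C(=O)[C@@H]4O)ccc3O)c2)Oc2cc(O)cc(O)c21 | target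

**Step count and risks**

Total step count: 8. Longest linear sequence: 6 steps (steps 3 to 8, from 2,2'-biphenol).

Steps most likely to fail:

Step 7 (proposed new method). The iodine–zinc exchange may stall on the electron-rich ring. The arylzinc may be protonated by the enolisable ketone before it reaches rhodium. The carbometalation of the electron-rich, peri-substituted chromone may be too slow. The enol silane may hydrolyse before it is oxidised, which would leave the 3-deoxy compound. The fallback uses known reactions only and sets out from 11. Miyaura borylation (B2pin2, PdCl2(dppf), KOAc, dioxane, 80 °C) should give (2S)-5,7-bis(benzyloxy)-2-[6,2'-bis(benzyloxy)-5'-(pinacolboryl)-[1,1'-biphenyl]-3-yl]chroman-4-one F1. Rh-catalysed asymmetric 1,4-addition of this boronate to chromone 4 under the conditions of step 6 (dioxane/H2O, 50 °C) should give the C2-symmetric (2S,2''S)-bis-flavanone hexabenzyl ether F2. Because the two chromanone rings of F2 are homotopic, mono-enolisation (LiHMDS 1.0 equiv with TMSCl as internal quench, THF, −78 °C) can give only one mono-enol silane, which is compound 13; there the fallback comes back to the route (DMDO, then citric acid, to 16). The price is a statistical mixture of F2 (recycled), 13 and the bis-enol silane.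

Step 6. Rhodium may insert into the C–I bond, or protodeboronation may outrun the slow insertion of the hindered chromone. Retro-oxa-Michael opening of the product may erode the enantiomeric purity. The fallback builds the flavanone by organocatalytic oxa-Michael cyclisation instead, from 7 and 2. Grignard 8 (from 7 as in step 5) is quenched with DMF to give 6,2'-bis(benzyloxy)-5'-iodo-[1,1'-biphenyl]-3-carbaldehyde F3. Ketone 2 is C-acylated through its dianion (LiHMDS, then Boc2O, THF, −78 °C) to tert-butyl 3-[2,4-bis(benzyloxy)-6-hydroxyphenyl]-3-oxopropanoate F4. Knoevenagel condensation of the two (piperidinium acetate, toluene) should give the alkylidene β-keto ester F5. Intramolecular oxa-Michael addition under a cinchona-derived bifunctional thiourea catalyst (toluene, −25 °C; the pseudo-enantiomer that gives 2S) should give tert-butyl (2S)-5,7-bis(benzyloxy)-2-[6,2'-bis(benzyloxy)-5'-iodo-[1,1'-biphenyl]-3-yl]-4-oxochroman-3-carboxylate F6. Warming with TsOH (toluene, 80 °C) removes the ester by loss of isobutene and decarboxylation and returns to the route at 11.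

Step 8. Cleavage of the hindered 5-O-benzyl ethers may be incomplete, or over-reduction may open the benzylic C2–O1 bonds of the two pyranone rings. The fallback replaces hydrogenolysis by Lewis-acid debenzylation with a cation scavenger (BCl3, pentamethylbenzene, CH2Cl2, −78 °C); it sets out from 16, comes back at 17 and makes no new compound.

**Further compounds**

F1 | step 7 | (2S)-5,7-bis(benzyloxy)-2-[6,2'-bis(benzyloxy)-5'-(4,4,5,5-tetramethyl-1,3,2-dioxaborolan-2-yl)-[1,1'-biphenyl]-3-yl]chroman-4-one | O=C1C[C@@H](c2ccc(OCc6ccccc6)c(-c3cc(B4OC(C)(C)C(C)(C)O4)ccc3OCc6ccccc6)c2)Oc2cc(OCc6ccccc6)cc(OCc6ccccc6)c21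
F2 | step 7 | (2S)-5,7-bis(benzyloxy)-2-{6,2'-bis(benzyloxy)-5'-[(2S)-5,7-bis(benzyloxy)-4-oxochroman-2-yl]-[1,1'-biphenyl]-3-yl}chroman-4-one | O=C1C[C@@H](c2ccc(OCc6ccccc6)c(-c3cc([C@H]4Oc5cc(OCc6ccccc6)cc(OCc6ccccc6)c5C(=O)C4)ccc3OCc6ccccc6)c2)Oc2cc(OCc6ccccc6)cc(OCc6ccccc6)c21
F3 | step 6 | 6,2'-bis(benzyloxy)-5'-iodo-[1,1'-biphenyl]-3-carbaldehyde | O=Cc1ccc(OCc2ccccc2)c(c1)-c1cc(I)ccc1OCc1ccccc1
F4 | step 6 | tert-butyl 3-[2,4-bis(benzyloxy)-6-hydroxyphenyl]-3-oxopropanoate | CC(C)(C)OC(=O)CC(=O)c1c(O)cc(OCc2ccccc2)cc1OCc1ccccc1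
F5 | step 6 | tert-butyl 2-[2,4-bis(benzyloxy)-6-hydroxybenzoyl]-3-[6,2'-bis(benzyloxy)-5'-iodo-[1,1'-biphenyl]-3-yl]prop-2-enoate (alkene geometry not controlled) | CC(C)(C)OC(=O)C(=Cc1ccc(OCc2ccccc2)c(c1)-c1cc(I)ccc1OCc1ccccc1)C(=O)c1c(O)cc(OCc2ccccc2)cc1OCc1ccccc1
F6 | step 6 | tert-butyl (2S)-5,7-bis(benzyloxy)-2-[6,2'-bis(benzyloxy)-5'-iodo-[1,1'-biphenyl]-3-yl]-4-oxochroman-3-carboxylate (C3 labile) | CC(C)(C)OC(=O)C1C(=O)c2c(OCc3ccccc3)cc(OCc3ccccc3)cc2O[C@@H]1c1ccc(OCc2ccccc2)c(c1)-c1cc(I)ccc1OCc1ccccc1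
F0 | step 8 | none | none
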